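**Plan**

1. Retrosynthetic cuts, in order: the two prenyl–C bonds at the ring CH2; the trione ring at two C–C bonds (C(acyl)–C(=O) and CH2–C(=O), both carbonyls on the spiro carbon), leaving a β-diketone dianion and a bicyclic lactone ester; the lactone C–O bond together with the bond from the malonate carbon to the isopropenyl CH2; the CH3–C(OH) bond; the two C–C bonds at C2 and C3 of cyclopentanone.
2. Forward: the cyclopentane first (from cyclopent-2-en-1-one), then the cyclohexane and a bridging γ-lactone in one oxidative radical step, then the trione ring last by a [3+3] Claisen cascade, then twofold C-prenylation.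
3. Enabling feature: in the target the OH on the cyclohexane carbon C(CH3)(OH) is axial and syn (1,3-diaxial) to one of the two carbonyl carbons on the spiro carbon, the C=O between the spiro carbon and the gem-diprenyl carbon; the two can be tied as a γ-lactone, which tells the two acyl arms of the spiro carbon apart.
4. Stereochemistry: C3 of the cyclopentanone from a catalytic asymmetric conjugate addition; the neighbouring ring-fusion carbon from trans enolate trapping; the cyclopentane carbinol from methyl addition anti to the side chain; the cyclohexane carbinol and the spiro carbon from the lactone (only the syn ester can lactonise, and the lactone carbonyl becomes the ketone beside the diprenyl carbon).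

Key step: step 5

Assumption: 3 is used as the freshly distilled commercial monomer, and of the two antipodes of the ferrocenyl diphosphine in step 1 the one is taken that gives the 3R enolate 4.

**Step 1**
Reactants: 1 cyclopent-2-en-1-one; 2 prop-1-en-2-ylmagnesium bromide; 3 dimethyl 2-methylidenepropanedioate
Product: 5 dimethyl 2-{[(1S,5R)-2-oxo-5-(prop-1-en-2-yl)cyclopentyl]methyl}propanedioate, via magnesium enolate 4 (not isolated)
Conditions: CuBr·SMe2 (5 mol %), (R)-1-[(S)-2-(diphenylphosphino)ferrocenyl]ethyldicyclohexylphosphine (6 mol %), t-BuOMe, −78 °C, 2 added slowly; then 3 (1.05 equiv), −78 °C; aq. NH4Cl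
Reagents that add atoms: prop-1-en-2-ylmagnesium bromide 2, CC(=C)[Mg]Br; dimethyl 2-methylidenepropanedioate 3, C=C(C(=O)OC)C(=O)OC
Why: Copper-catalysed asymmetric conjugate addition of the Grignard reagent should set C3 (R) under control of the chiral diphosphine, and the regiodefined magnesium enolate is then trapped in a Michael addition by 3 on the face anti to the new isopropenyl group, which gives the 2,3-trans ketone.

**Step 2**
Reactants: 5 dimethyl 2-{[(1S,5R)-2-oxo-5-(prop-1-en-2-yl)cyclopentyl]methyl}propanedioate; 6 methylmagnesium bromide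
Product: 7 dimethyl 2-{[(1S,2R,5R)-2-hydroxy-2-methyl-5-(prop-1-en-2-yl)cyclopentyl]methyl}propanedioate
Conditions: 6 (2.3 equiv), CeCl3 (dried, 2.5 equiv), THF, −78 → −30 °C; aq. NH4Cl
Reagents that add atoms: methylmagnesium bromide 6, C[Mg]Br
Why: Grignard 1,2-addition in the presence of CeCl3 (the first equivalent only deprotonates the malonate, which shields both esters) should occur on the carbonyl face anti to the adjacent C2 side chain, so that the new hydroxyl is cis to that chain and the methyl trans.

**Step 3**
Reactants: 7 dimethyl 2-{[(1S,2R,5R)-2-hydroxy-2-methyl-5-(prop-1-en-2-yl)cyclopentyl]methyl}propanedioate; 8 triethylsilyl trifluoromethanesulfonate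
Product: 9 dimethyl 2-{[(1S,2R,5R)-2-methyl-5-(prop-1-en-2-yl)-2-(triethylsilyloxy)cyclopentyl]methyl}propanedioate
Conditions: 8 (1.5 equiv), 2,6-lutidine (2 equiv), CH2Cl2, −78 → 0 °C
Reagents that add atoms: triethylsilyl trifluoromethanesulfonate 8, CC[Si](CC)(CC)OS(=O)(=O)C(F)(F)F
Why: Silyl ether formation masks the tertiary alcohol, which would otherwise close a δ-lactone onto the cis malonate ester in the hot acetic acid of the next step and so block the carbocyclisation.

**Step 4**
Reactants: 9 dimethyl 2-{[(1S,2R,5R)-2-methyl-5-(prop-1-en-2-yl)-2-(triethylsilyloxy)cyclopentyl]methyl}propanedioate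
Product: 11 methyl (1S,2R,5R,6S,8S)-5-hydroxy-1,5-dimethyl-9-oxo-10-oxatricyclo[6.2.1.0(2,6)]undecane-8-carboxylate (bridged lactone ester), via silyl lactone ester 10 (not isolated)
Conditions: Mn(OAc)3·2H2O (2.2 equiv), degassed AcOH, 60 °C; then 2 M aq. HCl, THF, rt
Reagents that add atoms: none
Why: Oxidative free-radical cyclisation with lactone termination: trivalent manganese oxidises the malonate to a malonyl radical that closes 6-endo onto the CH2 end of the isopropenyl group (5-exo would need a trans-fused bicyclo[3.3.0]octane), the tertiary radical is oxidised to the cation and captured by the only ester carbonyl that can reach it, the axial one, which sets the methyl-bearing carbinol carbon and the quaternary carbon together, and aqueous acid then cleaves the silyl ether.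

**Step 5**
Reactants: 11 methyl (1S,2R,5R,6S,8S)-5-hydroxy-1,5-dimethyl-9-oxo-10-oxatricyclo[6.2.1.0(2,6)]undecane-8-carboxylate; 12 5-methylhexane-2,4-dione
Product: 15 (1R,3'R,3a'S,7'S,7a'R)-3',4,7'-trihydroxy-3',7'-dimethyl-3-(2-methylpropanoyl)-1',2',3',3a',4',6',7',7a'-octahydrospiro[cyclohex-3-ene-1,5'-indene]-2,6-dione (spiro trione), via dilithio diketone 13 (not isolated), via triketo ester 14 (not isolated)
Conditions: 12 (2.5 equiv), LiN(iPr)2 (6 equiv), THF, −78 → 0 °C; 11 added at 0 °C, then rt → 50 °C; 1 M aq. HCl to pH 4 at 0 °C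
Reagents that add atoms: 5-methylhexane-2,4-dione 12, CC(=O)CC(=O)C(C)C
Why: Proposed new method: The terminal carbanion of dianion 13 adds to the lactone carbonyl of 11, the tetrahedral intermediate opens to the tertiary alkoxide and triketo ester 14, whose new CH2 is deprotonated at once, and the central diketone carbon of this polyanion then attacks the methyl ester and expels methoxide (Claisen condensation), so that two C–C bonds, the trione ring and the 2-methylpropanoyl group arise in one flask. The closest known reaction types are the acylation of β-diketone dianions at the terminal carbon by esters and lactones and the biomimetic Claisen cyclisation of 3,5,7-triketo esters to acylphloroglucinols; new is their union on a 2-(methoxycarbonyl) lactone whose quaternary carbon keeps the ring from aromatising. The ring closes in the 6-exo-trig mode (carbanion onto the ester C=O, then loss of methoxide). No stereocentre is created, but the spiro carbon takes its configuration in the new ring from the lactone of 11: the axial carbonyl, syn to the C–O bond of the cyclohexane carbinol carbon, is joined to the terminal carbon (the later diprenyl carbon), and the equatorial ester carbonyl to the acyl-bearing carbon. The step needs attack of the dianion on the lactone before the ester (the reverse order would give the spiro epimer) and C- instead of O-acylation in the closure; the first should follow from the strain and the fixed s-cis geometry of the bridged γ-lactone set against an equatorial neopentyl-type methyl ester, the second from the reversibility of O-acylation under methoxide and the stability of the β-triketone enolate.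

**Step 6**
Reactants: 15 spiro trione; 16 1-bromo-3-methylbut-2-ene
Product: 17 target
Conditions: 16 (2.3 equiv), NaOMe (3.3 equiv), MeOH, 0 °C → rt
Reagents that add atoms: 1-bromo-3-methylbut-2-ene 16, CC(C)=CCBr
Why: Twofold enolate C-alkylation of the only unsubstituted ring carbon, the CH2 between two carbonyl groups, under the protic conditions used for gem-diprenylation of acylphloroglucinols to lupulone-type β-triketones (hydrogen bonding disfavours O-alkylation); no stereocentre is formed and the acyl-bearing carbon cannot be alkylated.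

**Compound list**

1 | cyclopent-2-en-1-one | O=C1C=CCC1 | starting material
2 | prop-1-en-2-ylmagnesium bromide | CC(=C)[Mg]Br | starting material
3 | dimethyl 2-methylidenepropanedioate | C=C(C(=O)OC)C(=O)OC | starting material
4 | bromomagnesium (3R)-3-(prop-1-en-2-yl)cyclopent-1-en-1-olate | CC(=C)[C@@H]1CCC(O[Mg]Br)=C1 | intermediate (not isolated)
5 | dimethyl 2-{[(1S,5R)-2-oxo-5-(prop-1-en-2-yl)cyclopentyl]methyl}propanedioate (2,3-trans) | COC(=O)C(C[C@H]1[C@@H](CCC1=O)C(C)=C)C(=O)OC | intermediate
6 | methylmagnesium bromide | C[Mg]Br | starting material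
7 | dimethyl 2-{[(1S,2R,5R)-2-hydroxy-2-methyl-5-(prop-1-en-2-yl)cyclopentyl]methyl}propanedioate (OH cis to the side chain) | COC(=O)C(C[C@H]1[C@@H](CC[C@@]1(C)O)C(C)=C)C(=O)OC | intermediate
8 | triethylsilyl trifluoromethanesulfonate | CC[Si](CC)(CC)OS(=O)(=O)C(F)(F)F | starting material
9 | dimethyl 2-{[(1S,2R,5R)-2-methyl-5-(prop-1-en-2-yl)-2-(triethylsilyloxy)cyclopentyl]methyl}propanedioate | COC(=O)C(C[C@H]1[C@@H](CC[C@@]1(C)O[Si](CC)(CC)CC)C(C)=C)C(=O)OC | intermediate
10 | methyl (1S,2R,5R,6S,8S)-1,5-dimethyl-9-oxo-5-(triethylsilyloxy)-10-oxatricyclo[6.2.1.0(2,6)]undecane-8-carboxylate | COC(=O)[C@]12C[C@H]3[C@@H](CC[C@@]3(C)O[Si](CC)(CC)CC)[C@](C)(C1)OC2=O | intermediate (not isolated)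
11 | methyl (1S,2R,5R,6S,8S)-5-hydroxy-1,5-dimethyl-9-oxo-10-oxatricyclo[6.2.1.0(2,6)]undecane-8-carboxylate (trans-fused hydrindane; axial carbonyl tied as γ-lactone, equatorial CO2Me) | COC(=O)[C@]12C[C@H]3[C@@H](CC[C@@]3(C)O)[C@](C)(C1)OC2=O | intermediate
12 | 5-methylhexane-2,4-dione | CC(=O)CC(=O)C(C)C | starting material
13 | dilithium 5-methylhexa-1,3-diene-2,4-diolate | C=C(O[Li])C=C(O[Li])C(C)C | intermediate (not isolated)
14 | methyl (1R,3aR,4S,6R,7aS)-1,4-dihydroxy-1,4-dimethyl-6-(6-methyl-3,5-dioxoheptanoyl)octahydro-1H-indene-6-carboxylate (present as its lithium salt) | COC(=O)[C@]1(C(=O)CC(=O)CC(=O)C(C)C)C[C@H]2[C@@H](CC[C@@]2(C)O)[C@@](C)(O)C1 | intermediate (not isolated)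
15 | (1R,3'R,3a'S,7'S,7a'R)-3',4,7'-trihydroxy-3',7'-dimethyl-3-(2-methylpropanoyl)-1',2',3',3a',4',6',7',7a'-octahydrospiro[cyclohex-3-ene-1,5'-indene]-2,6-dione (the target without its two prenyl groups) | CC(C)C(=O)C1=C(O)CC(=O)[C@]2(C[C@H]3[C@@H](CC[C@@]3(C)O)[C@@](C)(O)C2)C1=O | intermediate
16 | 1-bromo-3-methylbut-2-ene | CC(C)=CCBr | starting material
17 | (1R,3'R,3a'S,7'S,7a'R)-3',4,7'-trihydroxy-3',7'-dimethyl-5,5-bis(3-methylbut-2-en-1-yl)-3-(2-methylpropanoyl)-1',2',3',3a',4',6',7',7a'-octahydrospiro[cyclohex-3-ene-1,5'-indene]-2,6-dione | CC(C)=CCC1(CC=C(C)C)C(=O)[C@]2(C[C@H]3[C@@H](CC[C@@]3(C)O)[C@@](C)(O)C2)C(=O)C(C(=O)C(C)C)=C1O | target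

**Step count and risks**

Total step count: 6. Longest linear sequence: 6 steps (from 1).

Steps most likely to fail:

Step 5. The dianion may add to the methyl ester before the lactone, which would end in the spiro epimer, or the Claisen closure onto the hindered ester may stall after the lactone has opened. The fallback fixes the order of the two acylations by reagent type and sets out from 11. LiOH in THF/H2O followed by acidification (only the syn acid can reclose onto the hydroxyl) should give (1S,2R,5R,6S,8S)-5-hydroxy-1,5-dimethyl-9-oxo-10-oxatricyclo[6.2.1.0(2,6)]undecane-8-carboxylic acid F1. 1,1'-Carbonyldiimidazole should convert it into the acyl imidazole F2. The magnesium enolate of 12 (MgCl2, Et3N, MeCN) is then C-acylated at its central carbon to the triketone lactone F3, with the tertiary alcohol left untouched. Excess LiN(SiMe3)2 in THF (−78 → 0 °C) should form the carbanion of the acetyl methyl group, which opens the lactone intramolecularly in a Claisen-type acyl transfer; the route is rejoined at 15.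

Step 1. Enantioselection may be poor with an sp2 Grignard reagent, direct 1,2-addition may compete, and the malonate anion may start oligomerisation of 3. The fallback replaces catalyst control by substrate control and sets out from 2 and 3 with commercial (S)-4-[(tert-butyldimethylsilyl)oxy]cyclopent-2-en-1-one (O=C1C=C[C@@H](O[Si](C)(C)C(C)(C)C)C1). Copper-mediated conjugate addition of 2 (CuBr·SMe2, THF, −78 °C) anti to the silyloxy group, followed by Michael trapping with 3, should give the all-trans silyloxy ketone F4. 1,8-Diazabicyclo[5.4.0]undec-7-ene in CH2Cl2 should eliminate the silanol to the cyclopentenone F5. Conjugate reduction with [(Ph3P)CuH]6 (benzene, rt), which leaves the isopropenyl group alone, rejoins the route at 5.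

Step 6. O-Prenylation and arrest after the first alkylation may compete with the second C-alkylation at the crowded carbon. The fallback sets out from 15 and builds the prenyl groups in two stages. Twofold Tsuji–Trost allylation with allyl methyl carbonate and Pd(PPh3)4 in THF (zerovalent palladium re-ionises any O-allyl enol ether, so the C-allyl products collect) should give the gem-diallyl trione F6. Twofold cross-metathesis with 2-methylbut-2-ene (second-generation Grubbs catalyst, CH2Cl2, 40 °C) rejoins the route at 17.

**Further compounds**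

F1 | step 5 | (1S,2R,5R,6S,8S)-5-hydroxy-1,5-dimethyl-9-oxo-10-oxatricyclo[6.2.1.0(2,6)]undecane-8-carboxylic acid | OC(=O)[C@]12C[C@H]3[C@@H](CC[C@@]3(C)O)[C@](C)(C1)OC2=O
F2 | step 5 | (1S,2R,5R,6S,8S)-5-hydroxy-8-(1H-imidazol-1-ylcarbonyl)-1,5-dimethyl-10-oxatricyclo[6.2.1.0(2,6)]undecan-9-one | O=C(n1ccnc1)[C@]12C[C@H]3[C@@H](CC[C@@]3(C)O)[C@](C)(C1)OC2=O
F3 | step 5 | 2-acetyl-1-[(1S,2R,5R,6S,8S)-5-hydroxy-1,5-dimethyl-9-oxo-10-oxatricyclo[6.2.1.0(2,6)]undecan-8-yl]-4-methylpentane-1,3-dione | CC(C)C(=O)C(C(C)=O)C(=O)[C@]12C[C@H]3[C@@H](CC[C@@]3(C)O)[C@](C)(C1)OC2=O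
F4 | step 1 | dimethyl 2-{[(1S,2R,3S)-3-[(tert-butyldimethylsilyl)oxy]-5-oxo-2-(prop-1-en-2-yl)cyclopentyl]methyl}propanedioate | COC(=O)C(C[C@H]1[C@@H]([C@@H](O[Si](C)(C)C(C)(C)C)CC1=O)C(C)=C)C(=O)OC
F5 | step 1 | dimethyl 2-{[(1S,5R)-2-oxo-5-(prop-1-en-2-yl)cyclopent-3-en-1-yl]methyl}propanedioate | COC(=O)C(C[C@H]1[C@@H](C=CC1=O)C(C)=C)C(=O)OC
F6 | step 6 | (1R,3'R,3a'S,7'S,7a'R)-3',4,7'-trihydroxy-3',7'-dimethyl-3-(2-methylpropanoyl)-5,5-di(prop-2-en-1-yl)-1',2',3',3a',4',6',7',7a'-octahydrospiro[cyclohex-3-ene-1,5'-indene]-2,6-dione | C=CCC1(CC=C)C(=O)[C@]2(C[C@H]3[C@@H](CC[C@@]3(C)O)[C@@](C)(O)C2)C(=O)C(C(=O)C(C)C)=C1O
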